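**Retrosynthetic overview**

- The strategy rests on ring C: its C4 oxygen, flanked by the 3,5-methoxy groups, sits para to the carbon that holds C2 of the dihydrobenzofuran. The O1–C2 bond is therefore made by oxidising the free ring C phenol of a 1,2-diarylpropane to its p-quinone methide and letting the ring D phenol add to the exocyclic carbon.
- The 1,2-diarylpropane comes from an Evans benzylation of a ring D arylacetyl imide with a ring C benzyl bromide (sets C3), followed by reduction, silylation, bromine-to-formyl exchange and removal of two allyl ethers.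
- The ring C phenol freed by the cyclisation is alkylated with a bromoacetyl oxazolidinone and joined by a boron aldol to a ring A–ring B aldehyde, which is itself made by the same alkylation/aldol pair. Labels: 7A/8A/9A are the side-chain carbons on ring A, 7B/8B/9B those on ring B.
- Both aldols give threo units, so 7A and 7B are inverted together by one double Mitsunobu esterification; Wittig extension to the E-enal and desilylation finish the route.
- Ring order: the four arenes are bought; the dihydrofuran is the only ring formed (step 14).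

Key step: step 14

Remark: the boron aldol of aryloxyacetyl imides gives syn (threo) adducts, so the (R)-auxiliary is used to fix 8A and 8B as S and the carbinol centres are inverted later. The silyl group on the dihydrobenzofuran CH2O is tert-butyldiphenylsilyl (not tert-butyldimethylsilyl) so that it survives the acetal hydrolysis of step 26. Compounds 1 and 25 are taken as purchasable.

**Route**

Step 1
Reactants: 1 5-bromo-2-hydroxy-3-methoxybenzaldehyde
Product: 2 2-(allyloxy)-5-bromo-3-methoxybenzaldehyde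
Conditions: allyl bromide, K2CO3, DMF, 50 °C
Reagents that add atoms: allyl bromide, C=CCBr
Why: Williamson etherification of the phenoxide should cap the ring D phenol as an allyl ether that tolerates the bases, hydrides and organolithium used before the cyclisation.

Step 2
Reactants: 2 2-(allyloxy)-5-bromo-3-methoxybenzaldehyde
Product: 3 2-(allyloxy)-5-bromo-1-methoxy-3-(2-methoxyethenyl)benzene (E/Z mixture)
Conditions: Ph3P(CH2OMe)Cl, KOtBu, THF, 0 °C to rt
Reagents that add atoms: (methoxymethyl)triphenylphosphonium chloride, COC[P+](c1ccccc1)(c1ccccc1)c1ccccc1.[Cl-]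
Why: Wittig methoxymethylenation of the aryl aldehyde should give the enol ether that carries the one extra carbon of the arylacetic acid.

Step 3
Reactants: 3 2-(allyloxy)-5-bromo-1-methoxy-3-(2-methoxyethenyl)benzene
Product: 4 2-[2-(allyloxy)-5-bromo-3-methoxyphenyl]acetaldehyde
Conditions: 2 M aq. HCl, THF, 50 °C; used crude
Reagents that add atoms: water, O
Why: Acid-catalysed enol ether hydrolysis should release the arylacetaldehyde while the aryl allyl ether and the bromide stay untouched.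

Step 4
Reactants: 4 2-[2-(allyloxy)-5-bromo-3-methoxyphenyl]acetaldehyde
Product: 5 2-[2-(allyloxy)-5-bromo-3-methoxyphenyl]acetic acid
Conditions: NaClO2, NaH2PO4, 2-methyl-2-butene, t-BuOH/H2O, rt
Reagents that add atoms: sodium chlorite, [Na+].[O-]Cl=O
Why: Pinnick oxidation should convert the aldehyde to the acid, the alkene scavenger protecting the allyl ether and the arene from hypochlorous acid.

Step 5
Reactants: 5 2-[2-(allyloxy)-5-bromo-3-methoxyphenyl]acetic acid; 6 (S)-4-benzyl-oxazolidin-2-one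
Product: 8 (S)-4-benzyl-3-{[2-(allyloxy)-5-bromo-3-methoxyphenyl]acetyl}oxazolidin-2-one, via mixed pivalic anhydride 7 (not isolated)
Conditions: t-BuCOCl, Et3N, THF, −20 °C; then 6, LiCl, rt
Reagents that add atoms: none
Why: N-acylation of the oxazolidinone through the mixed anhydride (LiCl-assisted) should install the Evans auxiliary on the arylacetic acid.

Step 6
Reactants: 9 syringaldehyde (4-hydroxy-3,5-dimethoxybenzaldehyde)
Product: 10 4-(allyloxy)-3,5-dimethoxybenzaldehyde
Conditions: allyl bromide, K2CO3, DMF, 50 °C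
Reagents that add atoms: allyl bromide, C=CCBr
Why: Williamson etherification should mask the ring C phenol with the same allyl group as ring D so that both are removed in one later step.

Step 7
Reactants: 10 4-(allyloxy)-3,5-dimethoxybenzaldehyde
Product: 11 [4-(allyloxy)-3,5-dimethoxyphenyl]methanol
Conditions: NaBH4, MeOH, 0 °C
Reagents that add atoms: none
Why: Borohydride reduction of the aldehyde should give the benzylic alcohol cleanly.

Step 8
Reactants: 11 [4-(allyloxy)-3,5-dimethoxyphenyl]methanol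
Product: 12 2-(allyloxy)-5-(bromomethyl)-1,3-dimethoxybenzene
Conditions: PBr3, CH2Cl2, 0 °C; used without storage
Reagents that add atoms: phosphorus tribromide, BrP(Br)Br
Why: Bromination of the electron-rich benzylic alcohol through its phosphite ester should give the reactive benzyl bromide.

Step 9
Reactants: 8 (S)-4-benzyl-3-{[2-(allyloxy)-5-bromo-3-methoxyphenyl]acetyl}oxazolidin-2-one; 12 2-(allyloxy)-5-(bromomethyl)-1,3-dimethoxybenzene
Product: 14 (S)-4-benzyl-3-[(S)-2-(2-allyloxy-5-bromo-3-methoxyphenyl)-3-(4-allyloxy-3,5-dimethoxyphenyl)propanoyl]oxazolidin-2-one, via sodium Z-enolate 13 (not isolated)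
Conditions: NaN(SiMe3)2, THF, −78 °C; then 12, −78 to −45 °C; AcOH quench at −78 °C
Reagents that add atoms: none
Why: Evans alkylation of the chelated Z-enolate should take the benzyl bromide on the face opposite the auxiliary benzyl group and so set the future C3 as S, the cold acidic quench guarding the acidic α-aryl centre against epimerisation.

Step 10
Reactants: 14 the alkylated imide
Product: 15 (S)-2-(2-allyloxy-5-bromo-3-methoxyphenyl)-3-(4-allyloxy-3,5-dimethoxyphenyl)propan-1-ol
Conditions: LiBH4, MeOH (1 equiv), THF, 0 °C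
Reagents that add atoms: none
Why: Reductive cleavage of the N-acyl oxazolidinone at 0 °C should give the primary alcohol and return the auxiliary without epimerising the benzylic centre.

Step 11
Reactants: 15 the primary alcohol
Product: 16 tert-butyldiphenylsilyl ether of 15
Conditions: t-BuPh2SiCl, imidazole, DMF, rt
Reagents that add atoms: tert-butyl(chloro)diphenylsilane, CC(C)(C)[Si](Cl)(c1ccccc1)c1ccccc1
Why: Silylation of the primary alcohol should give an ether robust enough for the organolithium, the oxidation and the later aqueous acid.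

Step 12
Reactants: 16 the silyl ether
Product: 18 4-allyloxy-3-[(S)-1-(4-allyloxy-3,5-dimethoxyphenyl)-3-(tert-butyldiphenylsilyloxy)propan-2-yl]-5-methoxybenzaldehyde, via aryllithium 17 (not isolated)
Conditions: n-BuLi, THF, −78 °C; then DMF, −78 °C to rt; H2O
Reagents that add atoms: N,N-dimethylformamide, CN(C)C=O
Why: Bromine–lithium exchange followed by formylation with DMF (Bouveault type) should place the formyl group para to the ring D oxygen, no other acidic or electrophilic site being present.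

Step 13
Reactants: 18 the bis(allyl ether) aldehyde
Product: 19 4-hydroxy-3-[(S)-1-(4-hydroxy-3,5-dimethoxyphenyl)-3-(tert-butyldiphenylsilyloxy)propan-2-yl]-5-methoxybenzaldehyde
Conditions: Pd(PPh3)4 (5 mol %), K2CO3, MeOH, rt, degassed
Reagents that add atoms: none
Why: Zerovalent palladium should ionise both aryl allyl ethers to π-allyl complexes that methanol captures (Tsuji–Trost deallylation), freeing the two phenols under conditions that spare the aldehyde and the silyl ether.

Step 14
Reactants: 19 the diphenol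
Product: 21 (2R,3S)-3-[(tert-butyldiphenylsilyloxy)methyl]-2-(4-hydroxy-3,5-dimethoxyphenyl)-7-methoxy-2,3-dihydrobenzofuran-5-carbaldehyde, via p-quinone methide 20 (not isolated)
Conditions: Ag2O (1.1 equiv), MgSO4, CH2Cl2, rt, dark
Reagents that add atoms: none
Why: Monovalent silver oxide should take two electrons and two protons from the electron-rich ring C phenol (through its phenoxyl radical) to give p-quinone methide 20, whose exocyclic carbon is the future C2. The ring D phenol then adds to that carbon in a 5-exo-trig oxa-conjugate addition that re-aromatises ring C and closes the dihydrofuran through the O1–C2 bond. The closest known reaction type is the Ag2O or DDQ oxidation of 4-alkyl-2,6-dimethoxyphenols to p-quinone methides with intramolecular heteroatom capture, as in phenylcoumaran formation. The new C2 centre is controlled by the existing C3 centre, since the aryl group should settle trans to the CH2OSi group and the reversibility of the addition through the quinone methide makes the trans (2R,3S) isomer the thermodynamic product as well. The step needs ring C to be oxidised and not ring D, which the substrate secures through the para formyl group on ring D (higher oxidation potential, no para benzylic hydrogen) against two donor methoxy groups on ring C. About one equivalent of oxidant in a dry non-aqueous medium should keep the aldehyde from oxidation to the acid and the product from dehydrogenation to the benzofuran.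

Step 15
Reactants: 22 (R)-4-benzyl-oxazolidin-2-one
Product: 24 (R)-4-benzyl-3-(bromoacetyl)oxazolidin-2-one, via lithium oxazolidinide 23 (not isolated)
Conditions: n-BuLi, THF, −78 °C; then BrCH2COBr, −78 °C
Reagents that add atoms: bromoacetyl bromide, BrCC(Br)=O
Why: N-acylation of the lithiated oxazolidinone by the acyl bromide should give the bromoacetyl imide used to carry the auxiliary onto both hindered phenols.

Step 16
Reactants: 25 4-hydroxy-3,5-dimethoxybenzonitrile; 24 (R)-4-benzyl-3-(bromoacetyl)oxazolidin-2-one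
Product: 26 (R)-4-benzyl-3-[(4-cyano-2,6-dimethoxyphenoxy)acetyl]oxazolidin-2-one
Conditions: K2CO3, acetone, rt
Reagents that add atoms: none
Why: Williamson etherification at the activated α-bromo carbonyl carbon should outrun attack of the phenoxide on the imide carbonyl and give the aryloxyacetyl imide of ring B, the nitrile serving as a latent formyl group.

Step 17
Reactants: 27 vanillin (4-hydroxy-3-methoxybenzaldehyde)
Product: 28 3-methoxy-4-(triisopropylsilyloxy)benzaldehyde
Conditions: iPr3SiCl, imidazole, DMF, rt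
Reagents that add atoms: chlorotriisopropylsilane, CC(C)[Si](Cl)(C(C)C)C(C)C
Why: Silylation should protect the ring A phenol as a base-tolerant aryl silyl ether that is removed only in the last step.

Step 18
Reactants: 26 the ring B aryloxyacetyl imide; 28 3-methoxy-4-(triisopropylsilyloxy)benzaldehyde
Product: 30 (R)-4-benzyl-3-[(2R,3S)-2-(4-cyano-2,6-dimethoxyphenoxy)-3-hydroxy-3-(3-methoxy-4-triisopropylsilyloxyphenyl)propanoyl]oxazolidin-2-one, via dibutylboron Z-enolate 29 (not isolated)
Conditions: Bu2BOTf, iPr2NEt, CH2Cl2, −78 to 0 °C; then 28, −78 to 0 °C; aq. NaH2PO4/Na2HPO4 (pH 7), MeOH, H2O2, 0 °C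
Reagents that add atoms: none
Why: Evans syn-aldol through the Zimmerman–Traxler chair of the Z-boron enolate should set 8A (later S) and 7A (S) under auxiliary control, giving the threo unit with the 8A configuration of the target.

Step 19
Reactants: 30 the aldol adduct
Product: 31 4-{[(1S,2S)-1,3-dihydroxy-1-(3-methoxy-4-triisopropylsilyloxyphenyl)propan-2-yl]oxy}-3,5-dimethoxybenzonitrile
Conditions: NaBH4, THF/H2O (4:1), 0 °C to rt
Reagents that add atoms: none
Why: Borohydride reduction of the activated imide carbonyl should release the 1,3-diol and the auxiliary while leaving the nitrile and the aryl silyl ether intact.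

Step 20
Reactants: 31 the threo diol
Product: 32 4-{[(4S,5S)-4-(3-methoxy-4-triisopropylsilyloxyphenyl)-2,2-dimethyl-1,3-dioxan-5-yl]oxy}-3,5-dimethoxybenzonitrile
Conditions: Me2C(OMe)2, pyridinium p-toluenesulfonate (cat.), CH2Cl2, rt
Reagents that add atoms: 2,2-dimethoxypropane, COC(C)(C)OC
Why: Acid-catalysed transketalisation should tie both hydroxyls into an acetonide so that no free hydroxyl enters the second aldol.

Step 21
Reactants: 32 the acetonide nitrile
Product: 34 4-{[(4S,5S)-4-(3-methoxy-4-triisopropylsilyloxyphenyl)-2,2-dimethyl-1,3-dioxan-5-yl]oxy}-3,5-dimethoxybenzaldehyde, via N-diisobutylaluminio aldimine 33 (not isolated)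
Conditions: iBu2AlH, toluene, −78 °C; aq. potassium sodium tartrate, rt
Reagents that add atoms: water, O
Why: Single hydride delivery to the aryl nitrile stops at the aluminium aldimine, whose hydrolysis should give the ring B aldehyde without touching acetonide or silyl ether.

Step 22
Reactants: 21 the dihydrobenzofuran phenol; 24 (R)-4-benzyl-3-(bromoacetyl)oxazolidin-2-one
Product: 35 (R)-4-benzyl-3-({4-[(2R,3S)-3-(tert-butyldiphenylsilyloxymethyl)-5-formyl-7-methoxy-2,3-dihydrobenzofuran-2-yl]-2,6-dimethoxyphenoxy}acetyl)oxazolidin-2-one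
Conditions: K2CO3, acetone, rt
Reagents that add atoms: none
Why: Williamson etherification of the hindered ring C phenoxide at the activated α-bromo carbonyl carbon should install the glycolate imide and at the same time remove the free phenol that makes the C2–O bond labile.

Step 23
Reactants: 35 the imide aldehyde
Product: 36 the 5-(1,3-dioxolan-2-yl) analogue of 35
Conditions: Me3SiOCH2CH2OSiMe3, Me3SiOTf (cat.), CH2Cl2, −78 to −20 °C; pyridine quench
Reagents that add atoms: 1,2-bis(trimethylsilyloxy)ethane, C[Si](C)(C)OCCO[Si](C)(C)C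
Why: Noyori acetalisation, driven by formation of hexamethyldisiloxane at low temperature, should mask the ring D aldehyde against the enolate and the hydride of the next two steps without harming the silyl ether or the imide.

Step 24
Reactants: 36 the dioxolane imide; 34 the ring A–ring B aldehyde
Product: 38 syn-aldol adduct joining 36 to 34 (imide α-carbon 8B R; carbinol 7B S), via dibutylboron Z-enolate 37 (not isolated)
Conditions: Bu2BOTf, iPr2NEt, CH2Cl2, −78 to 0 °C; then 34, −78 to 0 °C; aq. NaH2PO4/Na2HPO4 (pH 7), MeOH, H2O2, 0 °C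
Reagents that add atoms: none
Why: The second Evans syn-aldol should set 8B (later S) and 7B (S) under control of the (R)-auxiliary alone, the stereocentres of both partners lying too far from the reacting carbons to interfere and the amine base keeping the acetals safe from the boron triflate.

Step 25
Reactants: 38 the aldol adduct
Product: 39 the (7B S, 8B S) 1,3-diol (acetonide on unit A, dioxolane on ring D)
Conditions: NaBH4, THF/H2O (4:1), 0 °C to rt
Reagents that add atoms: none
Why: Borohydride reduction of the imide should give the 9B alcohol and return the auxiliary, the aldehyde being protected as its dioxolane.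

Step 26
Reactants: 39 the diol
Product: 40 the threo,threo tetraol aldehyde (7A S, 8A S, 7B S, 8B S)
Conditions: AcOH/THF/H2O (3:1:1), 40 °C
Reagents that add atoms: water, O
Why: Mild aqueous acid should hydrolyse the acetonide and the electron-rich aryl dioxolane together while the tert-butyldiphenylsilyl ether and the aryl triisopropylsilyl ether remain.

Step 27
Reactants: 40 the tetraol aldehyde
Product: 41 the 9A,9B-bis(tert-butyldimethylsilyl) ether of 40
Conditions: t-BuMe2SiCl (2.3 equiv), imidazole, DMF, 0 °C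
Reagents that add atoms: tert-butyl(chloro)dimethylsilane, CC(C)(C)[Si](C)(C)Cl
Why: Silylation should select the two primary hydroxyls over the two hindered secondary benzylic ones, leaving only 7A–OH and 7B–OH free.

Step 28
Reactants: 41 the bis-silyl diol
Product: 42 the 7A,7B-bis(4-nitrobenzoate) (7A R, 8A S, 7B R, 8B S)
Conditions: 4-nitrobenzoic acid, PPh3, DIAD (6 equiv each), toluene, 0 °C to rt
Reagents that add atoms: 4-nitrobenzoic acid, OC(=O)c1ccc(cc1)[N+](=O)[O-]
Why: Double Mitsunobu esterification should displace both alkoxyphosphonium groups by the carboxylate with inversion, turning the two threo units into the erythro (7R,8S) units of the target in one operation.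

Step 29
Reactants: 42 the bis(4-nitrobenzoate)
Product: 43 the erythro,erythro diol aldehyde
Conditions: K2CO3 (cat.), MeOH/THF, 0 °C
Reagents that add atoms: none
Why: Transesterification of the activated 4-nitrobenzoates with methanol should free both secondary alcohols with retention, the short cold treatment sparing the aryl triisopropylsilyl ether.

Step 30
Reactants: 43 the diol aldehyde
Product: 44 the E-enal (ring D 5-[(E)-3-oxoprop-1-enyl])
Conditions: Ph3P=CHCHO (2 equiv), toluene, 80 °C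
Reagents that add atoms: (triphenylphosphoranylidene)acetaldehyde, O=CC=P(c1ccccc1)(c1ccccc1)c1ccccc1
Why: Wittig reaction of the stabilised formyl ylide with the aryl aldehyde should give the E-configured cinnamaldehyde and tolerates the free secondary alcohols.

Step 31
Reactants: 44 the silylated enal
Product: 45 CNP0192639.1
Conditions: Bu4NF, AcOH (1:1), THF, 0 °C to rt
Reagents that add atoms: none
Why: Buffered fluoride should cleave the two tert-butyldimethylsilyl ethers, the tert-butyldiphenylsilyl ether and the aryl triisopropylsilyl ether without base damage to the enal or the p-hydroxybenzylic alcohol.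

**Compound list**

1 | 5-bromo-2-hydroxy-3-methoxybenzaldehyde | COc1cc(Br)cc(C=O)c1O | starting material
2 | 2-(allyloxy)-5-bromo-3-methoxybenzaldehyde | COc1cc(Br)cc(C=O)c1OCC=C | intermediate
3 | 2-(allyloxy)-5-bromo-1-methoxy-3-(2-methoxyethenyl)benzene (E/Z) | COC=Cc1cc(Br)cc(OC)c1OCC=C | intermediate
4 | 2-[2-(allyloxy)-5-bromo-3-methoxyphenyl]acetaldehyde | O=CCc1cc(Br)cc(OC)c1OCC=C | intermediate
5 | 2-[2-(allyloxy)-5-bromo-3-methoxyphenyl]acetic acid | OC(=O)Cc1cc(Br)cc(OC)c1OCC=C | intermediate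
6 | (S)-4-benzyl-oxazolidin-2-one | O=C1N[C@@H](Cc2ccccc2)CO1 | starting material
7 | mixed anhydride of 5 and pivalic acid (formed in the flask) | CC(C)(C)C(=O)OC(=O)Cc1cc(Br)cc(OC)c1OCC=C | intermediate
8 | (S)-4-benzyl-3-{[2-(allyloxy)-5-bromo-3-methoxyphenyl]acetyl}oxazolidin-2-one | C=CCOc1c(OC)cc(Br)cc1CC(=O)N1[C@@H](Cc2ccccc2)COC1=O | intermediate
9 | syringaldehyde | COc1cc(C=O)cc(OC)c1O | starting material
10 | 4-(allyloxy)-3,5-dimethoxybenzaldehyde | COc1cc(C=O)cc(OC)c1OCC=C | intermediate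
11 | [4-(allyloxy)-3,5-dimethoxyphenyl]methanol | COc1cc(CO)cc(OC)c1OCC=C | intermediate
12 | 2-(allyloxy)-5-(bromomethyl)-1,3-dimethoxybenzene | COc1cc(CBr)cc(OC)c1OCC=C | intermediate
13 | sodium Z-enolate of 8 (formed in the flask) | C=CCOc1c(OC)cc(Br)cc1/C=C(\[O-])N1[C@@H](Cc2ccccc2)COC1=O.[Na+] | intermediate
14 | (S)-4-benzyl-3-[(S)-2-(2-allyloxy-5-bromo-3-methoxyphenyl)-3-(4-allyloxy-3,5-dimethoxyphenyl)propanoyl]oxazolidin-2-one | C=CCOc1c(OC)cc(Br)cc1[C@H](Cc1cc(OC)c(OCC=C)c(OC)c1)C(=O)N1[C@@H](Cc2ccccc2)COC1=O | intermediate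
15 | (S)-2-(2-allyloxy-5-bromo-3-methoxyphenyl)-3-(4-allyloxy-3,5-dimethoxyphenyl)propan-1-ol | C=CCOc1c(OC)cc(Br)cc1[C@H](Cc1cc(OC)c(OCC=C)c(OC)c1)CO | intermediate
16 | tert-butyldiphenylsilyl ether of 15 | C=CCOc1c(OC)cc(Br)cc1[C@H](Cc1cc(OC)c(OCC=C)c(OC)c1)CO[Si](c1ccccc1)(c1ccccc1)C(C)(C)C | intermediate
17 | aryllithium from 16 (lithium in place of bromine; formed in the flask) | C=CCOc1c(OC)cc([Li])cc1[C@H](Cc1cc(OC)c(OCC=C)c(OC)c1)CO[Si](c1ccccc1)(c1ccccc1)C(C)(C)C | intermediate
18 | 4-allyloxy-3-[(S)-1-(4-allyloxy-3,5-dimethoxyphenyl)-3-(tert-butyldiphenylsilyloxy)propan-2-yl]-5-methoxybenzaldehyde | C=CCOc1c(OC)cc(C=O)cc1[C@H](Cc1cc(OC)c(OCC=C)c(OC)c1)CO[Si](c1ccccc1)(c1ccccc1)C(C)(C)C | intermediate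
19 | 4-hydroxy-3-[(S)-1-(4-hydroxy-3,5-dimethoxyphenyl)-3-(tert-butyldiphenylsilyloxy)propan-2-yl]-5-methoxybenzaldehyde (key-step precursor) | Oc1c(OC)cc(C=O)cc1[C@H](Cc1cc(OC)c(O)c(OC)c1)CO[Si](c1ccccc1)(c1ccccc1)C(C)(C)C | intermediate
20 | p-quinone methide from 19 (2,6-dimethoxy-4-alkylidenecyclohexa-2,5-dienone; formed in the flask) | Oc1c(OC)cc(C=O)cc1[C@H](C=C1C=C(OC)C(=O)C(OC)=C1)CO[Si](c1ccccc1)(c1ccccc1)C(C)(C)C | intermediate
21 | (2R,3S)-3-[(tert-butyldiphenylsilyloxy)methyl]-2-(4-hydroxy-3,5-dimethoxyphenyl)-7-methoxy-2,3-dihydrobenzofuran-5-carbaldehyde (key-step product) | COc1cc(cc(OC)c1O)[C@@H]1Oc2c(OC)cc(C=O)cc2[C@H]1CO[Si](c1ccccc1)(c1ccccc1)C(C)(C)C | intermediate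
22 | (R)-4-benzyl-oxazolidin-2-one | O=C1N[C@H](Cc2ccccc2)CO1 | starting material
23 | lithium salt of 22 (formed in the flask) | [Li+].O=C1[N-][C@H](Cc2ccccc2)CO1 | intermediate
24 | (R)-4-benzyl-3-(bromoacetyl)oxazolidin-2-one | BrCC(=O)N1[C@H](Cc2ccccc2)COC1=O | intermediate
25 | 4-hydroxy-3,5-dimethoxybenzonitrile | COc1cc(C#N)cc(OC)c1O | starting material
26 | (R)-4-benzyl-3-[(4-cyano-2,6-dimethoxyphenoxy)acetyl]oxazolidin-2-one | N#Cc1cc(OC)c(OCC(=O)N2[C@H](Cc3ccccc3)COC2=O)c(OC)c1 | intermediate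
27 | vanillin | COc1cc(C=O)ccc1O | starting material
28 | 3-methoxy-4-(triisopropylsilyloxy)benzaldehyde | COc1cc(C=O)ccc1O[Si](C(C)C)(C(C)C)C(C)C | intermediate
29 | dibutylboron Z-enolate of 26 (formed in the flask) | CCCCB(CCCC)O/C(=C\Oc1c(OC)cc(C#N)cc1OC)N1[C@H](Cc2ccccc2)COC1=O | intermediate
30 | (R)-4-benzyl-3-[(2R,3S)-2-(4-cyano-2,6-dimethoxyphenoxy)-3-hydroxy-3-(3-methoxy-4-triisopropylsilyloxyphenyl)propanoyl]oxazolidin-2-one | COc1cc(ccc1O[Si](C(C)C)(C(C)C)C(C)C)[C@H](O)[C@H](C(=O)N1[C@H](Cc2ccccc2)COC1=O)Oc1c(OC)cc(C#N)cc1OC | intermediate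
31 | 4-{[(1S,2S)-1,3-dihydroxy-1-(3-methoxy-4-triisopropylsilyloxyphenyl)propan-2-yl]oxy}-3,5-dimethoxybenzonitrile | COc1cc(ccc1O[Si](C(C)C)(C(C)C)C(C)C)[C@H](O)[C@H](CO)Oc1c(OC)cc(C#N)cc1OC | intermediate
32 | 4-{[(4S,5S)-4-(3-methoxy-4-triisopropylsilyloxyphenyl)-2,2-dimethyl-1,3-dioxan-5-yl]oxy}-3,5-dimethoxybenzonitrile | COc1cc(ccc1O[Si](C(C)C)(C(C)C)C(C)C)[C@@H]1OC(C)(C)OC[C@@H]1Oc1c(OC)cc(C#N)cc1OC | intermediate
33 | N-(diisobutylaluminio) aldimine from 32 (formed in the flask) | COc1cc(ccc1O[Si](C(C)C)(C(C)C)C(C)C)[C@@H]1OC(C)(C)OC[C@@H]1Oc1c(OC)cc(C=N[Al](CC(C)C)CC(C)C)cc1OC | intermediate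
34 | 4-{[(4S,5S)-4-(3-methoxy-4-triisopropylsilyloxyphenyl)-2,2-dimethyl-1,3-dioxan-5-yl]oxy}-3,5-dimethoxybenzaldehyde | COc1cc(ccc1O[Si](C(C)C)(C(C)C)C(C)C)[C@@H]1OC(C)(C)OC[C@@H]1Oc1c(OC)cc(C=O)cc1OC | intermediate
35 | (R)-4-benzyl-3-({4-[(2R,3S)-3-(tert-butyldiphenylsilyloxymethyl)-5-formyl-7-methoxy-2,3-dihydrobenzofuran-2-yl]-2,6-dimethoxyphenoxy}acetyl)oxazolidin-2-one | O=C(COc1c(OC)cc(cc1OC)[C@@H]1Oc2c(OC)cc(C=O)cc2[C@H]1CO[Si](c1ccccc1)(c1ccccc1)C(C)(C)C)N1[C@H](Cc2ccccc2)COC1=O | intermediate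
36 | 5-(1,3-dioxolan-2-yl) analogue of 35 | O=C(COc1c(OC)cc(cc1OC)[C@@H]1Oc2c(OC)cc(C3OCCO3)cc2[C@H]1CO[Si](c1ccccc1)(c1ccccc1)C(C)(C)C)N1[C@H](Cc2ccccc2)COC1=O | intermediate
37 | dibutylboron Z-enolate of 36 (formed in the flask) | CCCCB(CCCC)O/C(=C\Oc1c(OC)cc(cc1OC)[C@@H]1Oc2c(OC)cc(C3OCCO3)cc2[C@H]1CO[Si](c1ccccc1)(c1ccccc1)C(C)(C)C)N1[C@H](Cc2ccccc2)COC1=O | intermediate
38 | syn-aldol adduct of 36 and 34: (R)-4-benzyl-3-[(2R,3S)-2-(ring C aryloxy)-3-hydroxy-3-(ring B aryl)propanoyl]oxazolidin-2-one, unit A as (4S,5S)-acetonide | COc1cc(ccc1O[Si](C(C)C)(C(C)C)C(C)C)[C@@H]1OC(C)(C)OC[C@@H]1Oc1c(OC)cc(cc1OC)[C@H](O)[C@H](C(=O)N1[C@H](Cc2ccccc2)COC1=O)Oc1c(OC)cc(cc1OC)[C@@H]1Oc2c(OC)cc(C3OCCO3)cc2[C@H]1CO[Si](c1ccccc1)(c1ccccc1)C(C)(C)C | intermediate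
39 | (7B S, 8B S) 1,3-diol from 38 (unit A acetonide, ring D dioxolane) | COc1cc(ccc1O[Si](C(C)C)(C(C)C)C(C)C)[C@@H]1OC(C)(C)OC[C@@H]1Oc1c(OC)cc(cc1OC)[C@H](O)[C@H](CO)Oc1c(OC)cc(cc1OC)[C@@H]1Oc2c(OC)cc(C3OCCO3)cc2[C@H]1CO[Si](c1ccccc1)(c1ccccc1)C(C)(C)C | intermediate
40 | threo,threo tetraol aldehyde (7A S, 8A S, 7B S, 8B S) | COc1cc(ccc1O[Si](C(C)C)(C(C)C)C(C)C)[C@H](O)[C@H](CO)Oc1c(OC)cc(cc1OC)[C@H](O)[C@H](CO)Oc1c(OC)cc(cc1OC)[C@@H]1Oc2c(OC)cc(C=O)cc2[C@H]1CO[Si](c1ccccc1)(c1ccccc1)C(C)(C)C | intermediate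
41 | 9A,9B-bis(tert-butyldimethylsilyl) ether of 40 | COc1cc(ccc1O[Si](C(C)C)(C(C)C)C(C)C)[C@H](O)[C@H](CO[Si](C)(C)C(C)(C)C)Oc1c(OC)cc(cc1OC)[C@H](O)[C@H](CO[Si](C)(C)C(C)(C)C)Oc1c(OC)cc(cc1OC)[C@@H]1Oc2c(OC)cc(C=O)cc2[C@H]1CO[Si](c1ccccc1)(c1ccccc1)C(C)(C)C | intermediate
42 | 7A,7B-bis(4-nitrobenzoate), erythro,erythro (7A R, 8A S, 7B R, 8B S) | COc1cc(ccc1O[Si](C(C)C)(C(C)C)C(C)C)[C@@H](OC(=O)c1ccc(cc1)[N+](=O)[O-])[C@H](CO[Si](C)(C)C(C)(C)C)Oc1c(OC)cc(cc1OC)[C@@H](OC(=O)c1ccc(cc1)[N+](=O)[O-])[C@H](CO[Si](C)(C)C(C)(C)C)Oc1c(OC)cc(cc1OC)[C@@H]1Oc2c(OC)cc(C=O)cc2[C@H]1CO[Si](c1ccccc1)(c1ccccc1)C(C)(C)C | intermediate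
43 | erythro,erythro diol aldehyde (7A R, 8A S, 7B R, 8B S), silyl groups retained | COc1cc(ccc1O[Si](C(C)C)(C(C)C)C(C)C)[C@@H](O)[C@H](CO[Si](C)(C)C(C)(C)C)Oc1c(OC)cc(cc1OC)[C@@H](O)[C@H](CO[Si](C)(C)C(C)(C)C)Oc1c(OC)cc(cc1OC)[C@@H]1Oc2c(OC)cc(C=O)cc2[C@H]1CO[Si](c1ccccc1)(c1ccccc1)C(C)(C)C | intermediate
44 | E-enal of 43 (fully silylated target) | COc1cc(ccc1O[Si](C(C)C)(C(C)C)C(C)C)[C@@H](O)[C@H](CO[Si](C)(C)C(C)(C)C)Oc1c(OC)cc(cc1OC)[C@@H](O)[C@H](CO[Si](C)(C)C(C)(C)C)Oc1c(OC)cc(cc1OC)[C@@H]1Oc2c(OC)cc(/C=C/C=O)cc2[C@H]1CO[Si](c1ccccc1)(c1ccccc1)C(C)(C)C | intermediate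
45 | CNP0192639.1 | COc1cc([C@@H](O)[C@H](CO)Oc2c(OC)cc([C@@H](O)[C@H](CO)Oc3c(OC)cc([C@@H]4Oc5c(OC)cc(/C=C/C=O)cc5[C@H]4CO)cc3OC)cc2OC)ccc1O | target

**Step count**

Total: 31 steps. Longest linear sequence: 21 steps (1–5, 9–14, 22–31).

**Steps most likely to fail**

Step 14 (oxidative ring closure). The oxidation may not stay on ring C (attack at the ring D phenoxide or the aldehyde), the quinone methide may tautomerise to the 4-hydroxystilbene before it is trapped, or the product may be dehydrogenated further to the benzofuran. The fallback forms the O1–C2 bond by acid-catalysed substitution of a C2 benzylic alcohol, not by oxidation. It sets out from acid 5: acylation of the (R)-oxazolidinone 22 (t-BuCOCl, Et3N, LiCl) would give the (R)-auxiliary arylacetyl imide F1. A Bu2BOTf/iPr2NEt syn-aldol with aldehyde 10 would give the β-hydroxy imide F2; because the boron aldol uses the enolate face opposite to that of the alkylation, the (R)-auxiliary sets the future C3 in the same sense as in 14. LiBH4 would give the 1,3-diol F3, t-BuPh2SiCl/imidazole the primary silyl ether F4, n-BuLi (2.2 equiv) then DMF the aldehyde F5, and Pd(PPh3)4/K2CO3/MeOH the deallylated triol F6. Pyridinium p-toluenesulfonate in CH2Cl2 should then ionise the p-hydroxybenzylic alcohol and let the ring D phenol close to the trans-dihydrobenzofuran, which is compound 21, where the route is rejoined.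

Step 28 (double Mitsunobu inversion). The electron-rich benzylic alkoxyphosphonium ions may ionise, which would give partial retention at 7A or 7B or elimination to enol ethers. The fallback replaces inversion by oxidation and chelation-controlled reduction. It sets out from 41: Dess–Martin periodinane with NaHCO3 would give the 7A,7B-diketone F7. Zn(BH4)2 in Et2O at −20 °C should reduce both ketones through the chelate of the carbonyl and the α-aryloxy oxygen to the erythro alcohols, and it reduces the aldehyde as well, giving the triol F8. TEMPO/PhI(OAc)2 should then reoxidise only the primary benzylic alcohol, which gives compound 43.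

Step 30 (Wittig to the enal). The enal product is more electrophilic than the electron-rich aryl aldehyde, so a second olefination to the dienal and incomplete conversion may compete. The fallback goes through the ester oxidation level. It sets out from 43: Ph3P=CHCO2Et in toluene at 80 °C would give the E-cinnamate F9, which cannot react further with the ylide. iBu2AlH in CH2Cl2 at −78 °C would give the allylic alcohol F10, and TEMPO/PhI(OAc)2, selective for the primary allylic alcohol over the secondary ones, should give compound 44.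

**Further compounds**

F1 | step 14 | (R)-4-benzyl-3-{[2-(allyloxy)-5-bromo-3-methoxyphenyl]acetyl}oxazolidin-2-one | C=CCOc1c(OC)cc(Br)cc1CC(=O)N1[C@H](Cc2ccccc2)COC1=O
F2 | step 14 | (R)-4-benzyl-3-[(2R,3R)-2-(2-allyloxy-5-bromo-3-methoxyphenyl)-3-(4-allyloxy-3,5-dimethoxyphenyl)-3-hydroxypropanoyl]oxazolidin-2-one | C=CCOc1c(OC)cc(Br)cc1[C@H]([C@@H](O)c1cc(OC)c(OCC=C)c(OC)c1)C(=O)N1[C@H](Cc2ccccc2)COC1=O
F3 | step 14 | (1R,2S)-2-(2-allyloxy-5-bromo-3-methoxyphenyl)-1-(4-allyloxy-3,5-dimethoxyphenyl)propane-1,3-diol | C=CCOc1c(OC)cc(Br)cc1[C@H]([C@@H](O)c1cc(OC)c(OCC=C)c(OC)c1)CO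
F4 | step 14 | 3-O-tert-butyldiphenylsilyl ether of F3 | C=CCOc1c(OC)cc(Br)cc1[C@H]([C@@H](O)c1cc(OC)c(OCC=C)c(OC)c1)CO[Si](c1ccccc1)(c1ccccc1)C(C)(C)C
F5 | step 14 | 4-allyloxy-3-[(1R,2S)-1-(4-allyloxy-3,5-dimethoxyphenyl)-1-hydroxy-3-(tert-butyldiphenylsilyloxy)propan-2-yl]-5-methoxybenzaldehyde | C=CCOc1c(OC)cc(C=O)cc1[C@H]([C@@H](O)c1cc(OC)c(OCC=C)c(OC)c1)CO[Si](c1ccccc1)(c1ccccc1)C(C)(C)C
F6 | step 14 | 4-hydroxy-3-[(1R,2S)-1-hydroxy-1-(4-hydroxy-3,5-dimethoxyphenyl)-3-(tert-butyldiphenylsilyloxy)propan-2-yl]-5-methoxybenzaldehyde | Oc1c(OC)cc(C=O)cc1[C@H]([C@@H](O)c1cc(OC)c(O)c(OC)c1)CO[Si](c1ccccc1)(c1ccccc1)C(C)(C)C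
F7 | step 28 | 7A,7B-diketone of 41 (8A S, 8B S) | COc1cc(ccc1O[Si](C(C)C)(C(C)C)C(C)C)C(=O)[C@H](CO[Si](C)(C)C(C)(C)C)Oc1c(OC)cc(cc1OC)C(=O)[C@H](CO[Si](C)(C)C(C)(C)C)Oc1c(OC)cc(cc1OC)[C@@H]1Oc2c(OC)cc(C=O)cc2[C@H]1CO[Si](c1ccccc1)(c1ccccc1)C(C)(C)C
F8 | step 28 | erythro,erythro triol with ring D hydroxymethyl in place of formyl | COc1cc(ccc1O[Si](C(C)C)(C(C)C)C(C)C)[C@@H](O)[C@H](CO[Si](C)(C)C(C)(C)C)Oc1c(OC)cc(cc1OC)[C@@H](O)[C@H](CO[Si](C)(C)C(C)(C)C)Oc1c(OC)cc(cc1OC)[C@@H]1Oc2c(OC)cc(CO)cc2[C@H]1CO[Si](c1ccccc1)(c1ccccc1)C(C)(C)C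
F9 | step 30 | ethyl (E)-cinnamate of 43 | COc1cc(ccc1O[Si](C(C)C)(C(C)C)C(C)C)[C@@H](O)[C@H](CO[Si](C)(C)C(C)(C)C)Oc1c(OC)cc(cc1OC)[C@@H](O)[C@H](CO[Si](C)(C)C(C)(C)C)Oc1c(OC)cc(cc1OC)[C@@H]1Oc2c(OC)cc(/C=C/C(=O)OCC)cc2[C@H]1CO[Si](c1ccccc1)(c1ccccc1)C(C)(C)C
F10 | step 30 | (E)-allylic alcohol from F9 | COc1cc(ccc1O[Si](C(C)C)(C(C)C)C(C)C)[C@@H](O)[C@H](CO[Si](C)(C)C(C)(C)C)Oc1c(OC)cc(cc1OC)[C@@H](O)[C@H](CO[Si](C)(C)C(C)(C)C)Oc1c(OC)cc(cc1OC)[C@@H]1Oc2c(OC)cc(/C=C/CO)cc2[C@H]1CO[Si](c1ccccc1)(c1ccccc1)C(C)(C)C
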